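A ratio of 1.77 between two highest readings is our way in: alder reads 16.6% of complex with one exchanged at 6.00 h, elm 9.4% at 3.00 h, while the charge ratio c(incoming ligand)/c(starting complex) goes from 1.90 to 0.475.

| setting | alder | elm | flask |
|---|---|---|---|
| starting complex | 10 mM | 40 mM | 20 mM |
| incoming ligand | 19 mM | 19 mM | 19.0 mM |
| remark | run made earlier | run made earlier |  |
| time |  |  | 20 h |

- alder (time / h: complex with one exchanged / %): 1.33: 8.7; 3.00: 13.9; 6.00: 16.6; 12.0: 13.8
- elm (time / h: complex with one exchanged / %): 1.33: 6.2; 3.00: 9.4; 6.00: 8.1; 12.0: 5.0

(readings scatter by 0.3 percentage points)

* the moment within 20 h at which there is most complex with one exchanged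
* the amount of complex with one exchanged, in percent of the starting complex charged, at that time

We define the peak exponent, an apparent order at a fixed charge of incoming ligand, as the logarithm of the ratio of highest readings over the logarithm of the ratio of charge ratios: 0.410. The flask has the same ligand charge as both runs and a charge ratio of 0.950, so from alder the exponent gives 12.5%. The flask's charge ratio stands midway between the two on a logarithmic scale, so that figure is the geometric mean of the two highest readings, and the geometric mean of their times gives 4.24 h.

But those highest readings stand at different times, so their mean need not be the top of the mean curve. We check: the geometric mean of the alder and elm readings is 11.4% at 3.00 h and 11.6% at 6.00 h. These are nearly level, and our figure stands 0.9 percentage points above the higher one. We commit to 12.5% near 4.24 h, with an error in the percentage of that size.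

The forecast, stepping rates forward, says 4.1 h and 12.3%, “between elm and alder”.

The flask tops at 5.25 h with 13.3%, 0.80 points above our figure and later than our 4.24 h. The top is broad: 13.1% stands at 6.56 h and 11.6% at 10.5 h. Put back into the peak exponent, the flask's top gives 0.321 from the alder reading to the flask and 0.499 from the flask to the elm reading, steeper on the low-ratio side.

    starting complex + incoming ligand ⇌ leaving ligand + complex with one exchanged (K = 1.90, k = 4.60 L mol⁻¹ h⁻¹)
    starting complex + complex with one exchanged → side product (k = 7.30 L mol⁻¹ h⁻¹)
    complex with one exchanged + incoming ligand ⇌ leaving ligand + complex with two exchanged (K = 15.0, k = 13.0 L mol⁻¹ h⁻¹)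

The neighbour flask holds the starting complex and cuts the incoming ligand to 4.8 mM, 0.240 equiv, so it lowers the charge ratio by another route than the one the exponent was read on; taken over as a trial, the exponent 0.410 carried down from 13.3% gives 7.56%. The computed peak there is 5.62%, lower than that.

The numbers in the tables stem from a simulated flask with constants of no real substance.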